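The ten-membered ring is cut at C6–C7. In the carbocycle the free C6 carbinol sits next to C7, whose isopropyl group is read as a hydrogenated isopropenyl group. C6(OH)–C7–C11(=C12) is then a homoallylic alcohol, the signature of a [2,3]-Wittig shift. Reconnecting O6 to C12 gives the precursor: a 13-membered cyclic bis-allylic ether holding both E ring alkenes, a Z C7=C11 alkene and the C8 silyl ether from (R)-glycidol. One deprotonation at C6 then forges C6–C7, cleaves O–C12, contracts the ring to the germacrane carbocycle and sets C6 and C7 under control of C8. Hydrogenation and ferulate attachment finish the synthesis.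

Key step: step 13

Remarks

- **Atom labels.** The ring runs C1=C10 (E, CH3 on C10), C2, C3, C4=C5 (E, CH3 on C4), C6 (free carbinol), C7 (isopropyl), C8 (ferulate), C9 (CH2). C11 is the branch carbon on C7. C12 is the branch terminus that carries oxygen before the contraction. Open-chain compounds keep these labels.
- **Stereochemical check.**
  - The target is 6S,7S,8S. The stereocentre of (R)-glycidol becomes C8 (S) and none of its bonds is ever broken.
  - On the zigzag C5–C6–C7–C11, the C6 hydroxyl and C8 lie syn. This is the outcome expected from a Z allyl unit in an exo envelope.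
  - Attack anti to the C8 oxygen with H8 in the alkene plane gives 7S.
  - The C7 descriptor reads R whenever O6 carries silicon. This is a change of CIP ranking, not of geometry.
- **Design points.**
  - (a) The 13-membered ether is closed from a C6 alkoxide onto a C12 chloride. The opposite polarity would place an alkoxide cis to the C8 silyl ether across the Z alkene and invite silyl migration.
  - (b) The C8 group is triethylsilyl because it must later leave beside a C6 tert-butyldimethylsilyl ether.
  - (c) After the contraction nothing is heated above room temperature or exposed to unbuffered acid, since 1(10),4-germacradienes undergo Cope rearrangement and transannular cyclisation.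
- **Assumption.** Ethyl 2-[bis(2,2,2-trifluoroethoxy)phosphoryl]propanoate, 9-BBN-H and lithium 2,2,6,6-tetramethylpiperidide are taken as purchased reagents.

Step 1
Reactants: 1 (R)-glycidol
Product: 2 (2S)-pent-4-yne-1,2-diol
Conditions: LiC≡CH·H2NCH2CH2NH2 (3 equiv), DMSO, slow addition of 1, 0 °C → rt; aq NH4Cl
Reagents that add atoms: lithium acetylide–ethylenediamine complex, [Li]C#C.NCCN
Why: Epoxide alkynylation: after the first equivalent has deprotonated the hydroxyl, acetylide opens the oxirane by SN2 attack at its unsubstituted carbon (future C9), the Payne shift of the glycidol alkoxide is degenerate, and the C–O bond at the stereocentre (future C8) is never broken, so its configuration is carried over.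

Step 2
Reactants: 2 (2S)-pent-4-yne-1,2-diol
Product: 4 (2S,4E)-5-iodo-4-methylpent-4-ene-1,2-diol, via alkenylalane 3 (not isolated)
Conditions: AlMe3 (5 equiv), Cp2ZrCl2 (0.5 equiv), CH2Cl2, 0 °C → rt; I2, THF, −30 °C; H2O
Reagents that add atoms: trimethylaluminium, C[Al](C)C; iodine, II
Why: Negishi carboalumination: zirconium-catalysed syn addition of CH3–Al puts methyl on the internal carbon (C10) and aluminium on the terminus (C1), the two hydroxyls ride along as dimethylaluminium alkoxides as free alkynols are known to do, and iodinolysis of the C–Al bond with retention fixes the E iodide.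

Step 3
Reactants: 4 (2S,4E)-5-iodo-4-methylpent-4-ene-1,2-diol
Product: 5 (2S,4E)-5-iodo-4-methyl-1,2-bis(triethylsilyloxy)pent-4-ene
Conditions: Et3SiCl (2.5 equiv), imidazole, CH2Cl2, 0 °C → rt
Reagents that add atoms: chlorotriethylsilane, CC[Si](Cl)(CC)CC
Why: Routine silyl ether formation at both hydroxyls, chosen because the pair can be told apart in the next step without a separate deprotection.

Step 4
Reactants: 5 (2S,4E)-5-iodo-4-methyl-1,2-bis(triethylsilyloxy)pent-4-ene
Product: 6 (2S,4E)-5-iodo-4-methyl-2-(triethylsilyloxy)pent-4-enal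
Conditions: (COCl)2, DMSO, CH2Cl2, −78 → −40 °C; Et3N, −78 → 0 °C
Reagents that add atoms: none
Why: Swern oxidation applied directly to the bis-silyl ether: the chlorosulfonium reagent exchanges only with the unhindered primary triethylsilyl ether, whose alkoxysulfonium salt collapses to the aldehyde on addition of base, while the secondary C8 ether stays and the cold, brief base contact spares the α-stereocentre.

Step 5
Reactants: 6 (2S,4E)-5-iodo-4-methyl-2-(triethylsilyloxy)pent-4-enal
Product: 7 ethyl (2Z,4S,6E)-7-iodo-2,6-dimethyl-4-(triethylsilyloxy)hepta-2,6-dienoate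
Conditions: ethyl 2-[bis(2,2,2-trifluoroethoxy)phosphoryl]propanoate, KN(SiMe3)2, 18-crown-6, THF, −78 °C
Reagents that add atoms: ethyl 2-[bis(2,2,2-trifluoroethoxy)phosphoryl]propanoate, CCOC(=O)C(C)P(=O)(OCC(F)(F)F)OCC(F)(F)F
Why: Still–Gennari olefination: the electron-poor trifluoroethyl phosphonate with a dissociated potassium counter-ion eliminates fast from the kinetic adduct and so gives the Z trisubstituted enoate (C8 cis to the C12 carbonyl), and −78 °C protects the α-silyloxy stereocentre.

Step 6
Reactants: 8 (E)-3-methylpent-2-en-4-yn-1-ol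
Product: 9 4-methoxybenzyl (2E)-3-methylpent-2-en-4-yn-1-yl ether
Conditions: NaH, 4-methoxybenzyl chloride, Bu4NI (cat.), THF–DMF, 0 °C → rt
Reagents that add atoms: 4-methoxybenzyl chloride, COc1ccc(CCl)cc1
Why: Williamson etherification of the primary allylic alkoxide; the PMB group is picked because it later leaves under neutral oxidative conditions that spare a triethylsilyl ether and an allylic chloride.

Step 7
Reactants: 9 4-methoxybenzyl (2E)-3-methylpent-2-en-4-yn-1-yl ether
Product: 10 4-methoxybenzyl (2E)-3-methylpenta-2,4-dien-1-yl ether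
Conditions: H2 (1 atm), Pd/CaCO3 poisoned with Pb(OAc)2, quinoline, hexane–EtOAc, rt, stopped after one equivalent of H2
Reagents that add atoms: none
Why: Lindlar-type semihydrogenation stops the terminal alkyne at the vinyl stage on the lead- and quinoline-poisoned surface, leaves the E trisubstituted alkene and the benzylic ether alone, and gives the 1,3-diene needed for hydroboration.

Step 8
Reactants: 7 ethyl (2Z,4S,6E)-7-iodo-2,6-dimethyl-4-(triethylsilyloxy)hepta-2,6-dienoate; 10 4-methoxybenzyl (2E)-3-methylpenta-2,4-dien-1-yl ether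
Product: 12 ethyl (2Z,4S,6E,10E)-12-(4-methoxybenzyloxy)-2,6,10-trimethyl-4-(triethylsilyloxy)dodeca-2,6,10-trienoate, via B-alkyl-9-BBN adduct 11 (not isolated)
Conditions: 10, 9-BBN-H, THF, 0 °C → rt; then aq Cs2CO3, 7, Pd(dppf)Cl2, AsPh3, DMF, rt
Reagents that add atoms: none
Why: B-alkyl Suzuki–Miyaura coupling: 9-BBN-H adds only to the monosubstituted end of the diene with boron on the terminal carbon (C2), and the borate formed with base transfers this primary alkyl group to the alkenylpalladium iodide with retention of the E geometry at C1=C10, the ester, silyl ether and PMB ether all being tolerated at room temperature.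

Step 9
Reactants: 12 ethyl (2Z,4S,6E,10E)-12-(4-methoxybenzyloxy)-2,6,10-trimethyl-4-(triethylsilyloxy)dodeca-2,6,10-trienoate
Product: 13 (2Z,4S,6E,10E)-12-(4-methoxybenzyloxy)-2,6,10-trimethyl-4-(triethylsilyloxy)dodeca-2,6,10-trien-1-ol
Conditions: i-Bu2AlH (2.5 equiv), CH2Cl2, −78 °C; aqueous work-up
Reagents that add atoms: none
Why: 1,2-Reduction of the enoate by the aluminium hydride at low temperature gives the Z allylic alcohol without touching alkene geometry, silyl ether or PMB ether.

Step 10
Reactants: 13 (2Z,4S,6E,10E)-12-(4-methoxybenzyloxy)-2,6,10-trimethyl-4-(triethylsilyloxy)dodeca-2,6,10-trien-1-ol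
Product: 15 (2Z,4S,6E,10E)-1-chloro-12-(4-methoxybenzyloxy)-2,6,10-trimethyl-4-(triethylsilyloxy)dodeca-2,6,10-triene, via allylic mesylate 14 (not isolated)
Conditions: MsCl, 2,4,6-collidine, LiCl, DMF, 0 °C
Reagents that add atoms: lithium chloride, [Li+].[Cl-]
Why: Mesylation followed in the same flask by SN2 displacement with chloride converts primary allylic alcohols into unrearranged chlorides with retention of alkene geometry, and the leaving group is placed on C12 so that the later alkoxide is the remote one on C6 and no alkoxide ever sits cis to the migratable C8 silyl group.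

Step 11
Reactants: 15 (2Z,4S,6E,10E)-1-chloro-12-(4-methoxybenzyloxy)-2,6,10-trimethyl-4-(triethylsilyloxy)dodeca-2,6,10-triene
Product: 16 (2E,6E,9S,10Z)-12-chloro-3,7,11-trimethyl-9-(triethylsilyloxy)dodeca-2,6,10-trien-1-ol
Conditions: DDQ, CH2Cl2–pH 7 phosphate buffer, 0 °C
Reagents that add atoms: none
Why: Oxidative PMB cleavage by hydride abstraction from the electron-rich benzylic position and hydrolysis of the oxocarbenium ion, run buffered so that the triethylsilyl ether, the allylic chloride and the trisubstituted alkenes are left alone.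

Step 12
Reactants: 16 (2E,6E,9S,10Z)-12-chloro-3,7,11-trimethyl-9-(triethylsilyloxy)dodeca-2,6,10-trien-1-ol
Product: 17 (3Z,5S,7E,11E)-3,7,11-trimethyl-5-(triethylsilyloxy)-1-oxacyclotrideca-3,7,11-triene (13-membered ether, O bridging C6 and C12, 8S)
Conditions: NaH, Bu4NI (cat.), THF, syringe-pump addition of 16 (about 1 mM), 45 °C
Reagents that add atoms: none
Why: Intramolecular Williamson etherification under pseudo-high dilution: a primary allylic alkoxide displaces a primary allylic chloride (iodide relay), three rigid alkenes cut down the rotors of the chain, and this closure is the established entry to 13-membered bis-allylic ethers.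

Step 13
Reactants: 17 (3Z,5S,7E,11E)-3,7,11-trimethyl-5-(triethylsilyloxy)-1-oxacyclotrideca-3,7,11-triene
Product: 20 (6S,7S,8S)-7-isopropenyl-8-(triethylsilyloxy)germacra-1(10)E,4E-dien-6-ol, via C6-lithiated ether 18 (not isolated), via lithium C6-alkoxide 19 (not isolated)
Conditions: lithium 2,2,6,6-tetramethylpiperidide (3 equiv), THF, −78 → −20 °C; AcOH in THF, −78 °C
Reagents that add atoms: none
Why: The hindered lithium amide removes one allylic α-oxy proton at C6 and the oxyallyl anion 18 bonds from C6 to C7 through a five-centre envelope while O–C12 breaks and the C7=C11 π bond moves to C11=C12, which gives alkoxide 19 in a concerted suprafacial [2,3]-Wittig rearrangement. The closest known reaction type is the transannular [2,3]-Wittig contraction of 13-membered cyclic bis-allylic ethers to ten-membered homoallylic alcohols, here applied to a member with a Z alkene and a C8 silyloxy group. The ten-membered carbocycle arises by ring contraction, O, C12 and C11 leaving the 13-membered perimeter as the C6–C7 bond spans it, so the reacting ends are already held together and no end-to-end closure is needed. C7 is controlled by C8: A(1,3) strain against the cis C12 methylene keeps H8 in the alkene plane, the C8–O bond then stands roughly perpendicular to it, and C6, tethered on the C9 side, attacks the face anti to the silyloxy group. C6 is controlled by the Z geometry of C7=C11 combined with the exo position of the C4=C5 vinyl unit in the envelope (endo would press it against the C11 methyl), which translates into the syn C6–OH/C7–C8 relationship of the target. The step needs site selectivity for C6–H over C12–H, whose anion could expel the C8 silyloxide or shift onto C4; the substrate helps because the C12 protons lie cis to the bulky C8 carbinol carbon and are screened from the base, because the liberated amine allows a misplaced anion to be reprotonated, and because only the C6 anion attacks a CH alkene terminus rather than a fully substituted one, while the cold acidic quench keeps 19 from silyl migration or oxy-Cope chemistry.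

Step 14
Reactants: 20 (6S,7S,8S)-7-isopropenyl-8-(triethylsilyloxy)germacra-1(10)E,4E-dien-6-ol
Product: 21 (6S,7S,8S)-8-(triethylsilyloxy)germacra-1(10)E,4E-dien-6-ol (C7 isopropyl)
Conditions: H2 (1 atm), RhCl(PPh3)3 (10 mol %), toluene–EtOH, rt
Reagents that add atoms: none
Why: Homogeneous hydrogenation with the bulky rhodium phosphine complex discriminates by steric access, so the exocyclic 1,1-disubstituted alkene is reduced while the two trisubstituted ring alkenes are not; no stereocentre is created because C11 becomes an isopropyl methine.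

Step 15
Reactants: 21 (6S,7S,8S)-8-(triethylsilyloxy)germacra-1(10)E,4E-dien-6-ol
Product: 22 (6S,7R,8S)-6-(tert-butyldimethylsilyloxy)-8-(triethylsilyloxy)germacra-1(10)E,4E-diene
Conditions: TBSOTf, 2,6-lutidine, CH2Cl2, −78 → 0 °C
Reagents that add atoms: tert-butyldimethylsilyl triflate, CC(C)(C)[Si](C)(C)OS(=O)(=O)C(F)(F)F
Why: Silyl triflate silylation of the hindered allylic C6 hydroxyl under lutidine buffering, cold enough to leave the acid-sensitive 1,5-diene and the C8 triethylsilyl ether intact.

Step 16
Reactants: 22 (6S,7R,8S)-6-(tert-butyldimethylsilyloxy)-8-(triethylsilyloxy)germacra-1(10)E,4E-diene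
Product: 23 (6S,7R,8S)-6-(tert-butyldimethylsilyloxy)germacra-1(10)E,4E-dien-8-ol
Conditions: HF·pyridine, excess pyridine, THF, 0 °C
Reagents that add atoms: none
Why: Selective desilylation: buffered HF cleaves a triethylsilyl ether far faster than a secondary tert-butyldimethylsilyl ether, and the excess pyridine keeps the medium too weakly acidic for transannular cyclisation.

Step 17
Reactants: 24 ferulic acid
Product: 26 (E)-3-[4-(tert-butyldimethylsilyloxy)-3-methoxyphenyl]prop-2-enoic acid, via bis-silylated ferulate 25 (not isolated)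
Conditions: TBSCl (2.5 equiv), imidazole, DMF, rt; then AcOH–THF–H2O, rt
Reagents that add atoms: tert-butyldimethylsilyl chloride, CC(C)(C)[Si](C)(C)Cl
Why: Exhaustive silylation followed by mild aqueous acetolysis, which hydrolyses the very labile silyl ester but not the aryl silyl ether.

Step 18
Reactants: 23 (6S,7R,8S)-6-(tert-butyldimethylsilyloxy)germacra-1(10)E,4E-dien-8-ol; 26 (E)-3-[4-(tert-butyldimethylsilyloxy)-3-methoxyphenyl]prop-2-enoic acid
Product: 28 (6S,7R,8S)-6-(tert-butyldimethylsilyloxy)germacra-1(10)E,4E-dien-8-yl (E)-3-[4-(tert-butyldimethylsilyloxy)-3-methoxyphenyl]prop-2-enoate, via mixed anhydride 27 (not isolated)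
Conditions: 26, 2,4,6-trichlorobenzoyl chloride, Et3N, toluene, rt; then 23, DMAP, rt
Reagents that add atoms: none
Why: Yamaguchi esterification: the mixed anhydride is attacked by DMAP at the less hindered cinnamoyl carbonyl and the acylpyridinium ion acylates the hindered C8 hydroxyl at room temperature with retention at C8, since only the O–H bond is involved.

Step 19
Reactants: 28 (6S,7R,8S)-6-(tert-butyldimethylsilyloxy)germacra-1(10)E,4E-dien-8-yl (E)-3-[4-(tert-butyldimethylsilyloxy)-3-methoxyphenyl]prop-2-enoate
Product: 29 (6S,7S,8S)-6-hydroxygermacra-1(10)E,4E-dien-8-yl (E)-ferulate (CNP0378519.1)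
Conditions: Bu4NF, AcOH (equimolar), THF, 0 °C → rt
Reagents that add atoms: none
Why: Fluoride-driven cleavage of both silyl ethers, buffered with acetic acid so that neither phenoxide nor C6 alkoxide builds up and the ferulate neither migrates from O8 to O6 nor is cleaved.

Compound list

1 | (R)-glycidol | OC[C@@H]1CO1 | starting material
2 | (2S)-pent-4-yne-1,2-diol | OC[C@@H](O)CC#C | intermediate
3 | (E)-alkenyl(dimethyl)alane from 2, both oxygens as dimethylaluminium alkoxides | C[Al](C)OC[C@@H](O[Al](C)C)C/C(C)=C/[Al](C)C | intermediate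
4 | (2S,4E)-5-iodo-4-methylpent-4-ene-1,2-diol | OC[C@@H](O)C/C(C)=C/I | intermediate
5 | (2S,4E)-5-iodo-4-methyl-1,2-bis(triethylsilyloxy)pent-4-ene | CC[Si](CC)(CC)OC[C@@H](O[Si](CC)(CC)CC)C/C(C)=C/I | intermediate
6 | (2S,4E)-5-iodo-4-methyl-2-(triethylsilyloxy)pent-4-enal | O=C[C@@H](O[Si](CC)(CC)CC)C/C(C)=C/I | intermediate
7 | ethyl (2Z,4S,6E)-7-iodo-2,6-dimethyl-4-(triethylsilyloxy)hepta-2,6-dienoate | CCOC(=O)/C(C)=C\[C@@H](O[Si](CC)(CC)CC)C/C(C)=C/I | intermediate
8 | (E)-3-methylpent-2-en-4-yn-1-ol | C#C/C(C)=C/CO | starting material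
9 | 4-methoxybenzyl (2E)-3-methylpent-2-en-4-yn-1-yl ether | C#C/C(C)=C/COCc1ccc(OC)cc1 | intermediate
10 | 4-methoxybenzyl (2E)-3-methylpenta-2,4-dien-1-yl ether | C=C/C(C)=C/COCc1ccc(OC)cc1 | intermediate
11 | 9-[(3E)-5-(4-methoxybenzyloxy)-3-methylpent-3-en-1-yl]-9-borabicyclo[3.3.1]nonane | COc1ccc(COC/C=C(C)/CCB2C3CCCC2CCC3)cc1 | intermediate
12 | ethyl (2Z,4S,6E,10E)-12-(4-methoxybenzyloxy)-2,6,10-trimethyl-4-(triethylsilyloxy)dodeca-2,6,10-trienoate | CCOC(=O)/C(C)=C\[C@@H](O[Si](CC)(CC)CC)C/C(C)=C/CC/C(C)=C/COCc1ccc(OC)cc1 | intermediate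
13 | (2Z,4S,6E,10E)-12-(4-methoxybenzyloxy)-2,6,10-trimethyl-4-(triethylsilyloxy)dodeca-2,6,10-trien-1-ol | OC/C(C)=C\[C@@H](O[Si](CC)(CC)CC)C/C(C)=C/CC/C(C)=C/COCc1ccc(OC)cc1 | intermediate
14 | methanesulfonate of 13 | CS(=O)(=O)OC/C(C)=C\[C@@H](O[Si](CC)(CC)CC)C/C(C)=C/CC/C(C)=C/COCc1ccc(OC)cc1 | intermediate
15 | (2Z,4S,6E,10E)-1-chloro-12-(4-methoxybenzyloxy)-2,6,10-trimethyl-4-(triethylsilyloxy)dodeca-2,6,10-triene | ClC/C(C)=C\[C@@H](O[Si](CC)(CC)CC)C/C(C)=C/CC/C(C)=C/COCc1ccc(OC)cc1 | intermediate
16 | (2E,6E,9S,10Z)-12-chloro-3,7,11-trimethyl-9-(triethylsilyloxy)dodeca-2,6,10-trien-1-ol | ClC/C(C)=C\[C@@H](O[Si](CC)(CC)CC)C/C(C)=C/CC/C(C)=C/CO | intermediate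
17 | (3Z,5S,7E,11E)-3,7,11-trimethyl-5-(triethylsilyloxy)-1-oxacyclotrideca-3,7,11-triene | O1C/C(C)=C\[C@@H](O[Si](CC)(CC)CC)C/C(C)=C/CC/C(C)=C/C1 | intermediate
18 | C6-lithiated 17 (delocalised oxyallyllithium, drawn σ-bonded at C6) | O1C/C(C)=C\[C@@H](O[Si](CC)(CC)CC)C/C(C)=C/CC/C(C)=C/C1[Li] | intermediate
19 | lithium alkoxide of 20 | CC[Si](CC)(CC)O[C@H]1C/C(C)=C/CC/C(C)=C/[C@H](O[Li])[C@@H]1C(C)=C | intermediate
20 | (6S,7S,8S)-7-isopropenyl-8-(triethylsilyloxy)germacra-1(10)E,4E-dien-6-ol | CC[Si](CC)(CC)O[C@H]1C/C(C)=C/CC/C(C)=C/[C@H](O)[C@@H]1C(C)=C | intermediate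
21 | (6S,7S,8S)-8-(triethylsilyloxy)germacra-1(10)E,4E-dien-6-ol | CC[Si](CC)(CC)O[C@H]1C/C(C)=C/CC/C(C)=C/[C@H](O)[C@@H]1C(C)C | intermediate
22 | (6S,7R,8S)-6-(tert-butyldimethylsilyloxy)-8-(triethylsilyloxy)germacra-1(10)E,4E-diene | CC[Si](CC)(CC)O[C@H]1C/C(C)=C/CC/C(C)=C/[C@H](O[Si](C)(C)C(C)(C)C)[C@@H]1C(C)C | intermediate
23 | (6S,7R,8S)-6-(tert-butyldimethylsilyloxy)germacra-1(10)E,4E-dien-8-ol | O[C@H]1C/C(C)=C/CC/C(C)=C/[C@H](O[Si](C)(C)C(C)(C)C)[C@@H]1C(C)C | intermediate
24 | ferulic acid | COc1cc(/C=C/C(=O)O)ccc1O | starting material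
25 | tert-butyldimethylsilyl (E)-3-[4-(tert-butyldimethylsilyloxy)-3-methoxyphenyl]prop-2-enoate | COc1cc(/C=C/C(=O)O[Si](C)(C)C(C)(C)C)ccc1O[Si](C)(C)C(C)(C)C | intermediate
26 | (E)-3-[4-(tert-butyldimethylsilyloxy)-3-methoxyphenyl]prop-2-enoic acid | COc1cc(/C=C/C(=O)O)ccc1O[Si](C)(C)C(C)(C)C | intermediate
27 | mixed anhydride of 26 and 2,4,6-trichlorobenzoic acid | COc1cc(/C=C/C(=O)OC(=O)c2c(Cl)cc(Cl)cc2Cl)ccc1O[Si](C)(C)C(C)(C)C | intermediate
28 | (6S,7R,8S)-6-(tert-butyldimethylsilyloxy)germacra-1(10)E,4E-dien-8-yl (E)-3-[4-(tert-butyldimethylsilyloxy)-3-methoxyphenyl]prop-2-enoate | COc1cc(/C=C/C(=O)O[C@H]2C/C(C)=C/CC/C(C)=C/[C@H](O[Si](C)(C)C(C)(C)C)[C@@H]2C(C)C)ccc1O[Si](C)(C)C(C)(C)C | intermediate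
29 | (6S,7S,8S)-6-hydroxygermacra-1(10)E,4E-dien-8-yl (E)-ferulate | COc1cc(/C=C/C(=O)O[C@H]2C/C(C)=C/CC/C(C)=C/[C@H](O)[C@@H]2C(C)C)ccc1O | target

Total step count: 19. Longest linear sequence: 16 (steps 1–5, 8–16, 18, 19).

Steps most likely to fail

1. **Step 13.**
   - What may go wrong: proton removal at C12 instead of C6, followed by 1,4-loss of the C8 silyloxide or by the rival shift onto C4. Leakage through the endo envelope would also erode the C6 configuration.
   - Fallback (carbanion site fixed by tin–lithium exchange, Wittig–Still variant): it sets out from 16. MnO2 in CH2Cl2 oxidises the allylic alcohol to the chloro enal F1. One equivalent of Bu3SnLi, added at −78 °C in THF, should add to the aldehyde faster than it displaces chloride and give the α-hydroxystannane F2 (both C6 epimers). Closure under the conditions of step 12, kept at or below room temperature, gives the C6-stannylated 13-membered ether F3. n-BuLi in THF at −78 °C exchanges tin for lithium and delivers 18 without any contest between C–H sites. Both epimers converge because the oxyallyllithium is delocalised. The route is rejoined at 18 and continues to 20.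

2. **Step 12.**
   - What may go wrong: intermolecular etherification outrunning the 13-membered closure (oligomer formation), or base-induced loss of HCl from the allylic chloride.
   - Fallback (ether bond made intermolecularly, ring closed at C1–C2 by an intramolecular B-alkyl Suzuki–Miyaura coupling): it sets out from 7 and 8. i-Bu2AlH reduces 7 to the iodo dienol F4, and N-chlorosuccinimide/Me2S (Corey–Kim chlorination) gives the allylic chloride F5. Semihydrogenation of unprotected 8 as in step 7 gives (2E)-3-methylpenta-2,4-dien-1-ol F6. Its sodium alkoxide displaces the chloride of F5 to give the open-chain bis-allylic ether F7. 9-BBN-H adds to the terminal vinyl group to give the borane F8. F8 is fed slowly into Pd(dppf)Cl2, AsPh3 and Cs2CO3 in DMF–THF–H2O and closes the ring to 17, where the route is rejoined. Steps 6 and 8–12 are bypassed.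

3. **Step 14.**
   - What may go wrong: reduction or isomerisation of the strained ring alkenes, or binding of the catalyst by the 1,5-diene so that the hindered isopropenyl group is not reduced.
   - Fallback (hydroboration and deoxygenation in place of hydrogenation): it sets out from 20. TBSOTf/2,6-lutidine gives the isopropenyl bis-silyl ether F9. 9-BBN-H, which strongly prefers 1,1-disubstituted over trisubstituted alkenes, gives the primary borane F10 (C11 epimers, of no consequence). NaBO3·4H2O oxidises it to the primary alcohol F11, and MsCl/Et3N gives the mesylate F12. LiEt3BH replaces the mesylate by hydride, which turns the branch into isopropyl and rejoins the route at 22. Steps 14 and 15 are bypassed.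

Further compounds

F1 | step 13 | (2E,6E,9S,10Z)-12-chloro-3,7,11-trimethyl-9-(triethylsilyloxy)dodeca-2,6,10-trienal | ClC/C(C)=C\[C@@H](O[Si](CC)(CC)CC)C/C(C)=C/CC/C(C)=C/C=O
F2 | step 13 | (2E,6E,9S,10Z)-12-chloro-3,7,11-trimethyl-1-(tributylstannyl)-9-(triethylsilyloxy)dodeca-2,6,10-trien-1-ol, C6 epimers | ClC/C(C)=C\[C@@H](O[Si](CC)(CC)CC)C/C(C)=C/CC/C(C)=C/C(O)[Sn](CCCC)(CCCC)CCCC
F3 | step 13 | C6-(tributylstannyl) derivative of 17, C6 epimers | O1C/C(C)=C\[C@@H](O[Si](CC)(CC)CC)C/C(C)=C/CC/C(C)=C/C1[Sn](CCCC)(CCCC)CCCC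
F4 | step 12 | (2Z,4S,6E)-7-iodo-2,6-dimethyl-4-(triethylsilyloxy)hepta-2,6-dien-1-ol | OC/C(C)=C\[C@@H](O[Si](CC)(CC)CC)C/C(C)=C/I
F5 | step 12 | (1E,4S,5Z)-7-chloro-1-iodo-2,6-dimethyl-4-(triethylsilyloxy)hepta-1,5-diene | ClC/C(C)=C\[C@@H](O[Si](CC)(CC)CC)C/C(C)=C/I
F6 | step 12 | (2E)-3-methylpenta-2,4-dien-1-ol | C=C/C(C)=C/CO
F7 | step 12 | open-chain ether of F6 and F5 (O joining C6 and C12) | C=C/C(C)=C/COC/C(C)=C\[C@@H](O[Si](CC)(CC)CC)C/C(C)=C/I
F8 | step 12 | 9-BBN adduct of F7 (boron on C2) | C1CCC2CCCC1B2CC/C(C)=C/COC/C(C)=C\[C@@H](O[Si](CC)(CC)CC)C/C(C)=C/I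
F9 | step 14 | 6-O-tert-butyldimethylsilyl ether of 20 | CC[Si](CC)(CC)O[C@H]1C/C(C)=C/CC/C(C)=C/[C@H](O[Si](C)(C)C(C)(C)C)[C@@H]1C(C)=C
F10 | step 14 | 9-BBN adduct of F9 (boron on C12, C11 epimers) | CC[Si](CC)(CC)O[C@H]1C/C(C)=C/CC/C(C)=C/[C@H](O[Si](C)(C)C(C)(C)C)[C@@H]1C(C)CB2C3CCCC2CCC3
F11 | step 14 | C12 primary alcohol from F10 (C11 epimers) | CC[Si](CC)(CC)O[C@H]1C/C(C)=C/CC/C(C)=C/[C@H](O[Si](C)(C)C(C)(C)C)[C@@H]1C(C)CO
F12 | step 14 | methanesulfonate of F11 (C11 epimers) | CC[Si](CC)(CC)O[C@H]1C/C(C)=C/CC/C(C)=C/[C@H](O[Si](C)(C)C(C)(C)C)[C@@H]1C(C)COS(C)(=O)=O
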